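**Retrosynthetic overview**

1. The target is an eriodictyol unit (rings A, B, C; plain and single-primed locants) joined through C3 to C8'' of a naringenin unit (rings A'', C'' and its aryl ring; double- and triple-primed locants). The last operations are loss of a temporary tert-butoxycarbonyl group from C3, which then settles trans to C2, and hydrogenolysis of seven benzyl ethers.
2. Key disconnection C3–C8'': in one flask an achiral 2'-hydroxychalcone carrying that ester on its α-carbon closes ring C by thiourea-catalysed oxa-Michael addition (C2 by catalyst control), and the resulting β-ketoester is arylated at C3 by the aryllead triacetate of the finished lower flavanone.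
3. Enabling feature: C3 is the α-carbon of a 2'-hydroxychalcone and, with the temporary ester, the central carbon of a β-ketoester between C4=O and CO2t-Bu. Ring closure by the ring A hydroxyl (future O1) therefore creates exactly the soft carbon acid that lead ligand coupling needs. C8'' is the CH of phloroglucinol ring A'' between O1'' and the 7''-oxygen, where iodine, then tin, then lead can be placed.
4. Lower unit: ring C'' is closed by the same catalytic oxa-Michael reaction on the same β-ketoester building block (sets C2''), then decarboxylation and C8'' iodination. Both halves come from 2,4,6-trihydroxyacetophenone.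
5. Ring order: ring C'' first (step 5), ring C in the key step; all four benzene rings are bought.

Key step: step 9

Assumption: the quinine-derived thiourea N-[3,5-bis(trifluoromethyl)phenyl]-N'-[(8S,9S)-6'-methoxycinchonan-9-yl]thiourea is taken to deliver the (2R) series in the oxa-Michael closure. If it delivers (2S), its quinidine-derived pseudo-enantiomer is used in both cyclisations; the circular dichroism of the flavanone made in step 5 decides this before the key step.

**Route**

Step 1
Reactants: 1 2,4,6-trihydroxyacetophenone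
Product: 2 1-[2,4-bis(benzyloxy)-6-hydroxyphenyl]ethanone
Conditions: BnBr (2.1 equiv), K2CO3 (2.2 equiv), DMF, 25 °C
Reagents that add atoms: benzyl bromide, BrCc1ccccc1
Why: Williamson ether synthesis; the hydroxyl hydrogen-bonded to the acetyl carbonyl is the least nucleophilic and should stay free when two equivalents of benzyl bromide are used.

Step 2
Reactants: 2 1-[2,4-bis(benzyloxy)-6-hydroxyphenyl]ethanone
Product: 3 tert-butyl 3-[2,4-bis(benzyloxy)-6-hydroxyphenyl]-3-oxopropanoate
Conditions: LiN(SiMe3)2 (3.3 equiv), THF, −78 °C; Boc2O (1.05 equiv), −78 → 0 °C; aq NH4Cl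
Reagents that add atoms: di-tert-butyl dicarbonate, CC(C)(C)OC(=O)OC(=O)OC(C)(C)C
Why: Claisen-type C-acylation of the phenoxide–enolate dianion with a dicarbonate, the third equivalent of base holding the product as its enolate until the quench; a tert-butyl ester should not lactonise onto the free phenol to a 4-hydroxycoumarin.

Step 3
Reactants: 3 tert-butyl 3-[2,4-bis(benzyloxy)-6-hydroxyphenyl]-3-oxopropanoate; 4 3,4-bis(benzyloxy)benzaldehyde
Product: 5 tert-butyl 2-[2,4-bis(benzyloxy)-6-hydroxybenzoyl]-3-[3,4-bis(benzyloxy)phenyl]prop-2-enoate (E/Z mixture)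
Conditions: piperidine (0.2 equiv), AcOH (0.2 equiv), 4 Å molecular sieves, toluene, 25 °C
Reagents that add atoms: none
Why: Knoevenagel condensation under buffered amine catalysis with removal of water; the phenol stays hydrogen-bonded to the ketone and should not add to the new double bond in this weakly basic medium, and both alkene isomers converge in step 9.

Step 4
Reactants: 3 tert-butyl 3-[2,4-bis(benzyloxy)-6-hydroxyphenyl]-3-oxopropanoate; 6 4-(benzyloxy)benzaldehyde
Product: 7 tert-butyl 2-[2,4-bis(benzyloxy)-6-hydroxybenzoyl]-3-[4-(benzyloxy)phenyl]prop-2-enoate (E/Z mixture)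
Conditions: piperidine (0.2 equiv), AcOH (0.2 equiv), 4 Å molecular sieves, toluene, 25 °C
Reagents that add atoms: none
Why: Knoevenagel condensation as in step 3; both alkene isomers converge in step 5.

Step 5
Reactants: 7 tert-butyl 2-[2,4-bis(benzyloxy)-6-hydroxybenzoyl]-3-[4-(benzyloxy)phenyl]prop-2-enoate
Product: 10 (2R)-5,7-bis(benzyloxy)-2-[4-(benzyloxy)phenyl]chroman-4-one, via cyclised tert-butyl ester 8 (not isolated), via keto acid 9 (not isolated)
Conditions: quinine-derived thiourea (10 mol %), toluene, −25 °C; then TsOH·H2O (0.5 equiv), 80 °C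
Reagents that add atoms: none
Why: Thiourea-catalysed enantioselective oxa-Michael cyclisation of an alkylidene β-ketoester (6-endo-trig attack of the phenolic oxygen on the benzylidene carbon) sets C2'' under catalyst control, and acid then removes the tert-butyl ester as 2-methylpropene and the β-keto acid loses CO2 without touching C2''.

Step 6
Reactants: 10 (2R)-5,7-bis(benzyloxy)-2-[4-(benzyloxy)phenyl]chroman-4-one
Product: 11 (2R)-5,7-bis(benzyloxy)-2-[4-(benzyloxy)phenyl]-8-iodochroman-4-one
Conditions: N-iodosuccinimide (1.05 equiv), CF3CO2H (cat.), MeCN, 0 → 25 °C, dark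
Reagents that add atoms: N-iodosuccinimide, O=C1CCC(=O)N1I
Why: Electrophilic aromatic iodination; of the two free positions of ring A'', C8'' (para to the 5''-benzyloxy group, between O1'' and the 7''-benzyloxy group) should react in preference to C6'', which lies between two freely rotating benzyloxy groups, in line with the usual 8-selectivity of 5,7-di-O-alkylated flavonoids.

Step 7
Reactants: 11 (2R)-5,7-bis(benzyloxy)-2-[4-(benzyloxy)phenyl]-8-iodochroman-4-one
Product: 12 (2R)-5,7-bis(benzyloxy)-2-[4-(benzyloxy)phenyl]-8-(trimethylstannyl)chroman-4-one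
Conditions: Me3SnSnMe3 (1.5 equiv), Pd(PPh3)4 (5 mol %), toluene, 100 °C
Reagents that add atoms: hexamethylditin, C[Sn](C)(C)[Sn](C)(C)C
Why: Palladium-catalysed stannylation of an aryl iodide with a distannane (oxidative addition, transmetalation, reductive elimination) runs under neutral conditions, so the base-sensitive C2'' centre and the ketone are not at risk.

Step 8
Reactants: 12 (2R)-5,7-bis(benzyloxy)-2-[4-(benzyloxy)phenyl]-8-(trimethylstannyl)chroman-4-one
Product: 13 [(2R)-5,7-bis(benzyloxy)-2-[4-(benzyloxy)phenyl]-4-oxochroman-8-yl]lead triacetate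
Conditions: Pb(OAc)4 (1.05 equiv), Hg(OAc)2 (5 mol %), CHCl3, 25 → 40 °C; filtration through Celite, used directly
Reagents that add atoms: lead tetraacetate, CC(=O)O[Pb](OC(C)=O)(OC(C)=O)OC(C)=O
Why: Tin-to-lead exchange catalysed by Hg(OAc)2, the standard entry to aryllead triacetates; ipso substitution at the C–Sn bond fixes tetravalent lead at C8'', and the two ortho oxygen atoms stabilise the electron-rich aryllead triacetate.

Step 9
Reactants: 5 tert-butyl 2-[2,4-bis(benzyloxy)-6-hydroxybenzoyl]-3-[3,4-bis(benzyloxy)phenyl]prop-2-enoate; 13 [(2R)-5,7-bis(benzyloxy)-2-[4-(benzyloxy)phenyl]-4-oxochroman-8-yl]lead triacetate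
Product: 15 tert-butyl (2S,3R)-5,7-bis(benzyloxy)-2-[3,4-bis(benzyloxy)phenyl]-3-{(2R)-5,7-bis(benzyloxy)-2-[4-(benzyloxy)phenyl]-4-oxochroman-8-yl}-4-oxochromane-3-carboxylate (3-aryl trans to 2-aryl), via cyclised β-ketoester 14 (not isolated)
Conditions: quinine-derived thiourea (10 mol %), toluene, −25 °C; then AcOH (0.1 equiv), 13 (1.3 equiv), pyridine (4 equiv), CHCl3, −25 → 25 °C
Reagents that add atoms: none
Why: The quinuclidine of the bifunctional catalyst deprotonates the hydrogen-bonded ring A hydroxyl of 5 while the thiourea binds the β-ketoester, and the phenolic oxygen (future O1) adds to the benzylidene carbon (future C2) in a 6-endo-trig oxa-Michael closure of ring C, the closest known reaction being the thiourea-catalysed enantioselective cyclisation of alkylidene β-ketoesters to flavanones. C2 is set in this closure by the catalyst, which shields one face of the alkylidene. The enol of 14 then displaces an acetate on the tetravalent lead of 13 and reductive ligand coupling within the lead enolate joins C3 to C8'' with release of Pb(OAc)2, the closest known reaction being the Pinhey arylation of alkyl 4-oxochroman-3-carboxylates with aryllead triacetates used for isoflavanones. The quaternary C3 is set by the substrate, the aryl group arriving anti to the pseudoaxial C2 aryl group, but either epimer would serve because C3 is reset in step 10. The step needs carbon- rather than oxygen-arylation and reaction at the β-ketoester rather than at the plain ketone of 13, which the ligand-coupling mechanism secures because it accepts only soft, acidic carbon acids, and the site on ring A'' is fixed by the C–Pb bond. It also needs C2 to survive until C3 is arylated, which is secured by protonating the quinuclidine with acetic acid before warming so that pyridine is the only base, and after arylation C3 has no hydrogen and retro-oxa-Michael opening is no longer possible.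

Step 10
Reactants: 15 tert-butyl (2S,3R)-5,7-bis(benzyloxy)-2-[3,4-bis(benzyloxy)phenyl]-3-{(2R)-5,7-bis(benzyloxy)-2-[4-(benzyloxy)phenyl]-4-oxochroman-8-yl}-4-oxochromane-3-carboxylate
Product: 17 (2R,3S)-5,7-bis(benzyloxy)-2-[3,4-bis(benzyloxy)phenyl]-3-{(2R)-5,7-bis(benzyloxy)-2-[4-(benzyloxy)phenyl]-4-oxochroman-8-yl}chroman-4-one, via keto acid 16 (not isolated)
Conditions: TsOH·H2O (1.0 equiv), toluene, 80 °C
Reagents that add atoms: none
Why: Acid-mediated cleavage of the tert-butyl ester (loss of 2-methylpropene) and decarboxylation of the β-keto acid give the enol, whose ketonisation, reversible at this acidic C3–H, places the bulky 3-aryl group trans (diequatorial) to the 2-aryl group, so that C3 (S) is set by thermodynamic substrate control from C2, while in the absence of base C2 and C2'' should not open by retro-oxa-Michael reaction.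

Step 11
Reactants: 17 (2R,3S)-5,7-bis(benzyloxy)-2-[3,4-bis(benzyloxy)phenyl]-3-{(2R)-5,7-bis(benzyloxy)-2-[4-(benzyloxy)phenyl]-4-oxochroman-8-yl}chroman-4-one
Product: 18 (2R,3S)-2-(3,4-dihydroxyphenyl)-5,7-dihydroxy-3-[(2R)-5,7-dihydroxy-2-(4-hydroxyphenyl)-4-oxochroman-8-yl]chroman-4-one
Conditions: H2 (1 atm), 10% Pd/C, EtOAc–MeOH (1:1), 25 °C
Reagents that add atoms: none
Why: Hydrogenolysis of seven aryl benzyl ethers over Pd/C under neutral conditions should leave the three stereocentres, the two hydrogen-bonded ketones and the benzylic C2–O1 bonds untouched when stopped at full debenzylation.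

**Compound list**

1 | 2,4,6-trihydroxyacetophenone | CC(=O)c1c(O)cc(O)cc1O | starting material
2 | 1-[2,4-bis(benzyloxy)-6-hydroxyphenyl]ethanone | CC(=O)c1c(O)cc(OCc2ccccc2)cc1OCc1ccccc1 | intermediate
3 | tert-butyl 3-[2,4-bis(benzyloxy)-6-hydroxyphenyl]-3-oxopropanoate | CC(C)(C)OC(=O)CC(=O)c1c(O)cc(OCc2ccccc2)cc1OCc1ccccc1 | intermediate
4 | 3,4-bis(benzyloxy)benzaldehyde | O=Cc1ccc(OCc2ccccc2)c(OCc2ccccc2)c1 | starting material
5 | tert-butyl 2-[2,4-bis(benzyloxy)-6-hydroxybenzoyl]-3-[3,4-bis(benzyloxy)phenyl]prop-2-enoate (E/Z mixture, geometry not specified) | CC(C)(C)OC(=O)C(=Cc1ccc(OCc2ccccc2)c(OCc2ccccc2)c1)C(=O)c1c(O)cc(OCc2ccccc2)cc1OCc1ccccc1 | intermediate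
6 | 4-(benzyloxy)benzaldehyde | O=Cc1ccc(OCc2ccccc2)cc1 | starting material
7 | tert-butyl 2-[2,4-bis(benzyloxy)-6-hydroxybenzoyl]-3-[4-(benzyloxy)phenyl]prop-2-enoate (E/Z mixture, geometry not specified) | CC(C)(C)OC(=O)C(=Cc1ccc(OCc2ccccc2)cc1)C(=O)c1c(O)cc(OCc2ccccc2)cc1OCc1ccccc1 | intermediate
8 | tert-butyl (2R)-5,7-bis(benzyloxy)-2-[4-(benzyloxy)phenyl]-4-oxochromane-3-carboxylate (not isolated; C3 epimers and enol, C3 not specified) | CC(C)(C)OC(=O)C1C(=O)c2c(OCc3ccccc3)cc(OCc3ccccc3)cc2O[C@H]1c1ccc(OCc2ccccc2)cc1 | intermediate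
9 | (2R)-5,7-bis(benzyloxy)-2-[4-(benzyloxy)phenyl]-4-oxochromane-3-carboxylic acid (not isolated; C3 not specified) | OC(=O)C1C(=O)c2c(OCc3ccccc3)cc(OCc3ccccc3)cc2O[C@H]1c1ccc(OCc2ccccc2)cc1 | intermediate
10 | (2R)-5,7-bis(benzyloxy)-2-[4-(benzyloxy)phenyl]chroman-4-one | O=C1C[C@H](c2ccc(OCc3ccccc3)cc2)Oc2cc(OCc3ccccc3)cc(OCc3ccccc3)c21 | intermediate
11 | (2R)-5,7-bis(benzyloxy)-2-[4-(benzyloxy)phenyl]-8-iodochroman-4-one | O=C1C[C@H](c2ccc(OCc3ccccc3)cc2)Oc2c(I)c(OCc3ccccc3)cc(OCc3ccccc3)c21 | intermediate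
12 | (2R)-5,7-bis(benzyloxy)-2-[4-(benzyloxy)phenyl]-8-(trimethylstannyl)chroman-4-one | O=C1C[C@H](c2ccc(OCc3ccccc3)cc2)Oc2c([Sn](C)(C)C)c(OCc3ccccc3)cc(OCc3ccccc3)c21 | intermediate
13 | [(2R)-5,7-bis(benzyloxy)-2-[4-(benzyloxy)phenyl]-4-oxochroman-8-yl]lead triacetate | O=C1C[C@H](c2ccc(OCc3ccccc3)cc2)Oc2c([Pb](OC(C)=O)(OC(C)=O)OC(C)=O)c(OCc3ccccc3)cc(OCc3ccccc3)c21 | intermediate
14 | tert-butyl (2R)-5,7-bis(benzyloxy)-2-[3,4-bis(benzyloxy)phenyl]-4-oxochromane-3-carboxylate (not isolated; C3 epimers and enol, C3 not specified) | CC(C)(C)OC(=O)C1C(=O)c2c(OCc3ccccc3)cc(OCc3ccccc3)cc2O[C@H]1c1ccc(OCc2ccccc2)c(OCc2ccccc2)c1 | intermediate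
15 | tert-butyl (2S,3R)-5,7-bis(benzyloxy)-2-[3,4-bis(benzyloxy)phenyl]-3-{(2R)-5,7-bis(benzyloxy)-2-[4-(benzyloxy)phenyl]-4-oxochroman-8-yl}-4-oxochromane-3-carboxylate (C2 has the same spatial arrangement as in 14; its descriptor changes only through the priority rules) | O=C1C[C@H](c2ccc(OCc3ccccc3)cc2)Oc2c1c(OCc1ccccc1)cc(OCc1ccccc1)c2[C@]1(C(=O)OC(C)(C)C)C(=O)c2c(OCc3ccccc3)cc(OCc3ccccc3)cc2O[C@H]1c1ccc(OCc2ccccc2)c(OCc2ccccc2)c1 | intermediate
16 | (2S,3R)-5,7-bis(benzyloxy)-2-[3,4-bis(benzyloxy)phenyl]-3-{(2R)-5,7-bis(benzyloxy)-2-[4-(benzyloxy)phenyl]-4-oxochroman-8-yl}-4-oxochromane-3-carboxylic acid (not isolated) | O=C1C[C@H](c2ccc(OCc3ccccc3)cc2)Oc2c1c(OCc1ccccc1)cc(OCc1ccccc1)c2[C@]1(C(O)=O)C(=O)c2c(OCc3ccccc3)cc(OCc3ccccc3)cc2O[C@H]1c1ccc(OCc2ccccc2)c(OCc2ccccc2)c1 | intermediate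
17 | (2R,3S)-5,7-bis(benzyloxy)-2-[3,4-bis(benzyloxy)phenyl]-3-{(2R)-5,7-bis(benzyloxy)-2-[4-(benzyloxy)phenyl]-4-oxochroman-8-yl}chroman-4-one | O=C1C[C@H](c2ccc(OCc3ccccc3)cc2)Oc2c1c(OCc1ccccc1)cc(OCc1ccccc1)c2[C@@H]1C(=O)c2c(OCc3ccccc3)cc(OCc3ccccc3)cc2O[C@H]1c1ccc(OCc2ccccc2)c(OCc2ccccc2)c1 | intermediate
18 | (2R,3S)-2-(3,4-dihydroxyphenyl)-5,7-dihydroxy-3-[(2R)-5,7-dihydroxy-2-(4-hydroxyphenyl)-4-oxochroman-8-yl]chroman-4-one | O=C1C[C@H](c2ccc(O)cc2)Oc2c1c(O)cc(O)c2[C@@H]1C(=O)c2c(O)cc(O)cc2O[C@H]1c1ccc(O)c(O)c1 | target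

**Step count and risks**

Total step count: 11. Longest linear sequence: 10 steps (steps 1, 2, 4, 5, 6, 7, 8, 9, 10, 11).

Steps most likely to fail:

1. Step 9. The C2 configuration may erode through reversible oxa-Michael opening of the β-ketoester before the aryl group is transferred, or ligand coupling between the crowded C3 and the doubly ortho-substituted aryl group may be so slow that the lead reagent decomposes first. The fallback forms the same bond by palladium catalysis, without lead and without a β-ketoester at the coupling stage, and sets out from 5 and 11. Compound 5 is cyclised with the same thiourea catalyst to 14 and decarboxylated in the same flask (TsOH·H2O, toluene, 80 °C) through the keto acid (2R)-5,7-bis(benzyloxy)-2-[3,4-bis(benzyloxy)phenyl]-4-oxochromane-3-carboxylic acid F1 to the flavanone (2R)-5,7-bis(benzyloxy)-2-[3,4-bis(benzyloxy)phenyl]chroman-4-one F2. Soft enolisation (Me3SiOTf, Et3N, CH2Cl2, 0 °C), which avoids a free enolate and thus ring opening, should give the silyl enol ether (2R)-5,7-bis(benzyloxy)-2-[3,4-bis(benzyloxy)phenyl]-4-(trimethylsilyloxy)-2H-chromene F3. Palladium-catalysed α-arylation of F3 with iodide 11 under fluoride activation (Pd(dba)2, P(t-Bu)3, ZnF2, CsF, DMF, 80 °C), with C3 equilibrating to the trans isomer, comes back to the route at 17.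

2. Step 8. Tin-to-lead transfer at the hindered, doubly ortho-oxygenated carbon may be slow, so that protodestannylation or oxidation of the chromanone by Pb(OAc)4 competes. The fallback reaches the lead reagent through boron and sets out from 11. Miyaura borylation (B2pin2, PdCl2(dppf), KOAc, dioxane, 90 °C) should give the pinacol boronate (2R)-5,7-bis(benzyloxy)-2-[4-(benzyloxy)phenyl]-8-(4,4,5,5-tetramethyl-1,3,2-dioxaborolan-2-yl)chroman-4-one F4. Oxidative cleavage of the pinacol ester (NaIO4, NH4OAc, acetone–water, 25 °C) should give the boronic acid [(2R)-5,7-bis(benzyloxy)-2-[4-(benzyloxy)phenyl]-4-oxochroman-8-yl]boronic acid F5. Boron-to-lead exchange (Pb(OAc)4, Hg(OAc)2 cat., CHCl3, 40 °C), which is usually faster than the tin variant, comes back to the route at 13.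

3. Step 6. Iodination may not discriminate well enough between C8'' and C6'', or may go on to the diiodide. The fallback places the iodine before ring C'' exists, so that its position is fixed by which oxygen closes the ring, and sets out from 2. Iodination ortho to the free hydroxyl (BnMe3N·ICl2, CaCO3, CH2Cl2–MeOH, 25 °C) should give 1-[4,6-bis(benzyloxy)-2-hydroxy-3-iodophenyl]ethanone F6. Acylation as in step 2 should give tert-butyl 3-[4,6-bis(benzyloxy)-2-hydroxy-3-iodophenyl]-3-oxopropanoate F7, and Knoevenagel condensation with 6 as in step 4 should give tert-butyl 2-[4,6-bis(benzyloxy)-2-hydroxy-3-iodobenzoyl]-3-[4-(benzyloxy)phenyl]prop-2-enoate F8. Cyclisation and decarboxylation as in step 5 pass through tert-butyl (2R)-5,7-bis(benzyloxy)-2-[4-(benzyloxy)phenyl]-8-iodo-4-oxochromane-3-carboxylate F9 and (2R)-5,7-bis(benzyloxy)-2-[4-(benzyloxy)phenyl]-8-iodo-4-oxochromane-3-carboxylic acid F10. Because the only free hydroxyl, next to the iodine, becomes O1'', the iodine ends up at C8'', and the sequence comes back to the route at 11.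

Further compounds
F1 | step 9 | (2R)-5,7-bis(benzyloxy)-2-[3,4-bis(benzyloxy)phenyl]-4-oxochromane-3-carboxylic acid | OC(=O)C1C(=O)c2c(OCc3ccccc3)cc(OCc3ccccc3)cc2O[C@H]1c1ccc(OCc2ccccc2)c(OCc2ccccc2)c1
F2 | step 9 | (2R)-5,7-bis(benzyloxy)-2-[3,4-bis(benzyloxy)phenyl]chroman-4-one | O=C1C[C@H](c2ccc(OCc3ccccc3)c(OCc3ccccc3)c2)Oc2cc(OCc3ccccc3)cc(OCc3ccccc3)c21
F3 | step 9 | (2R)-5,7-bis(benzyloxy)-2-[3,4-bis(benzyloxy)phenyl]-4-(trimethylsilyloxy)-2H-chromene | C[Si](C)(C)OC1=C[C@H](c2ccc(OCc3ccccc3)c(OCc3ccccc3)c2)Oc2cc(OCc3ccccc3)cc(OCc3ccccc3)c21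
F4 | step 8 | (2R)-5,7-bis(benzyloxy)-2-[4-(benzyloxy)phenyl]-8-(4,4,5,5-tetramethyl-1,3,2-dioxaborolan-2-yl)chroman-4-one | O=C1C[C@H](c2ccc(OCc3ccccc3)cc2)Oc2c(B3OC(C)(C)C(C)(C)O3)c(OCc3ccccc3)cc(OCc3ccccc3)c21
F5 | step 8 | [(2R)-5,7-bis(benzyloxy)-2-[4-(benzyloxy)phenyl]-4-oxochroman-8-yl]boronic acid | O=C1C[C@H](c2ccc(OCc3ccccc3)cc2)Oc2c(B(O)O)c(OCc3ccccc3)cc(OCc3ccccc3)c21
F6 | step 6 | 1-[4,6-bis(benzyloxy)-2-hydroxy-3-iodophenyl]ethanone | CC(=O)c1c(O)c(I)c(OCc2ccccc2)cc1OCc1ccccc1
F7 | step 6 | tert-butyl 3-[4,6-bis(benzyloxy)-2-hydroxy-3-iodophenyl]-3-oxopropanoate | CC(C)(C)OC(=O)CC(=O)c1c(O)c(I)c(OCc2ccccc2)cc1OCc1ccccc1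
F8 | step 6 | tert-butyl 2-[4,6-bis(benzyloxy)-2-hydroxy-3-iodobenzoyl]-3-[4-(benzyloxy)phenyl]prop-2-enoate | CC(C)(C)OC(=O)C(=Cc1ccc(OCc2ccccc2)cc1)C(=O)c1c(O)c(I)c(OCc2ccccc2)cc1OCc1ccccc1
F9 | step 6 | tert-butyl (2R)-5,7-bis(benzyloxy)-2-[4-(benzyloxy)phenyl]-8-iodo-4-oxochromane-3-carboxylate | CC(C)(C)OC(=O)C1C(=O)c2c(OCc3ccccc3)cc(OCc3ccccc3)c(I)c2O[C@H]1c1ccc(OCc2ccccc2)cc1
F10 | step 6 | (2R)-5,7-bis(benzyloxy)-2-[4-(benzyloxy)phenyl]-8-iodo-4-oxochromane-3-carboxylic acid | OC(=O)C1C(=O)c2c(OCc3ccccc3)cc(OCc3ccccc3)c(I)c2O[C@H]1c1ccc(OCc2ccccc2)cc1
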